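**Plan**

- The spermine chain is numbered as 4,9-diazadodecane (C1–C3, N4, C5–C8, N9, C10–C12), with the two amide nitrogens on C1 and C12.
- The retrosynthesis cuts the two amide C–N bonds to the dihydrocaffeoyl units first, then the C2–C3 and C10–C11 bonds, and last the N4–C3 and N9–C10 bonds, arriving at 1,4-diaminobutane.
- Enabling feature: C3 and C10 each sit alpha to a secondary amine nitrogen (N4, N9), so each is the alpha-carbon of an N-Boc glycine whose carboxyl group can be exchanged for a CH2CH2–phthalimide unit (C2–C1–N and C11–C12–N). The only rings, the two catechol arenes, arrive intact and no ring is formed.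
- Forward, the chain grows from the centre outwards: C5–C8 diamine, then bis-glycine, then a double decarboxylative coupling that completes the twelve-atom chain with internal nitrogens as Boc carbamates and terminal nitrogens as phthalimides, then acylation and deprotection.
- The target is achiral, so no stereocentre has to be set or preserved.

Key step: step 4

Assumption: the target is taken as the neutral free base as drawn; it is expected to be stored most conveniently as its bis-hydrochloride 13, from which it is released in the work-up of the last step.

**Route**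

Step 1
Reactants: 1 1,4-diaminobutane
Product: 2 N,N'-di-Boc-1,4-diaminobutane
Conditions: Boc2O (2.1 equiv), CH2Cl2, 0 °C → rt
Reagents that add atoms: di-tert-butyl dicarbonate, CC(C)(C)OC(=O)OC(=O)OC(C)(C)C
Why: Carbamate formation (Boc protection) of both primary amines needs no added base and should give a bis-carbamate whose two N–H groups are the only acidic sites for the next step.

Step 2
Reactants: 2 N,N'-di-Boc-1,4-diaminobutane; 3 ethyl bromoacetate (two molecules incorporated)
Product: 4 diethyl N,N'-di-Boc-N,N'-butane-1,4-diylbisglycinate
Conditions: NaH (2.4 equiv), DMF, 0 °C; then 3 (2.5 equiv), 0 °C → rt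
Reagents that add atoms: none
Why: N-alkylation of the sodium carbamate by SN2 displacement on the reactive alpha-bromo ester installs both glycine units, and since each nitrogen already carries Boc it can be alkylated only once, which avoids the over-alkylation and pyrrolidine closure that a free amine with a 1,4-dihalide would suffer.

Step 3
Reactants: 4 diethyl N,N'-di-Boc-N,N'-butane-1,4-diylbisglycinate
Product: 5 N,N'-di-Boc-N,N'-butane-1,4-diylbisglycine
Conditions: LiOH·H2O (4 equiv), THF/H2O, rt; then 1 M HCl to pH 3, 0 °C
Reagents that add atoms: lithium hydroxide, [Li+].[OH-]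
Why: Ester saponification leaves the base-stable Boc carbamates untouched, and brief cold acidification to pH 3 should free the diacid without Boc loss.

Step 4
Reactants: 5 N,N'-di-Boc-N,N'-butane-1,4-diylbisglycine; 6 N-(2-bromoethyl)phthalimide (two molecules incorporated)
Product: 8 N1,N12-diphthaloyl-N4,N9-di-Boc-spermine, via mono-coupled acid 7 (not isolated)
Conditions: 6 (4 equiv), Ir[dF(CF3)ppy]2(dtbbpy)PF6 (4 mol %), NiCl2·glyme (20 mol %), 4,4'-di-tert-butyl-2,2'-bipyridine (20 mol %), K2CO3 (4 equiv), H2O (40 equiv), MeCN, degassed, blue LEDs (450 nm), 25 °C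
Reagents that add atoms: none
Why: Each potassium carboxylate of 5 is oxidised by the photoexcited trivalent iridium complex and loses CO2 to give a Boc-stabilised primary alpha-amino radical at C3 (then C10), while bipyridine-ligated zerovalent nickel adds oxidatively to the primary C–Br bond of 6, captures the radical as a trivalent dialkylnickel species and reductively eliminates the C2–C3 (then C10–C11) bond, the monovalent nickel left behind being returned to the zerovalent state by the reduced, divalent iridium complex. The closest known reaction is the NiCl2/photoredox decarboxylative C(sp3)–C(sp3) cross-coupling of N-Boc alpha-amino acids with primary alkyl bromides, run here twice on one molecule by way of the mono-coupled acid 7. No ring is closed and no stereocentre is created. The step needs cross-coupling to prevail over protodecarboxylation to the N-methyl carbamate, O-alkylation of the carboxylate by 6, loss of HBr from 6 and radical dimerisation. This should be secured by both partners being primary and unhindered, by the excess of 6, by the heterogeneous K2CO3/water/MeCN medium that keeps the concentration of free carboxylate low, by the imide nitrogen of 6 having no N–H that could cyclise onto the bromide or bind nickel, and by the four-methylene spacer that lets the two glycine arms react independently.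

Step 5
Reactants: 8 N1,N12-diphthaloyl-N4,N9-di-Boc-spermine
Product: 9 N4,N9-di-Boc-spermine
Conditions: N2H4·H2O (8 equiv), EtOH, 70 °C; filter
Reagents that add atoms: none
Why: Ing–Manske hydrazinolysis removes both phthalimides as insoluble phthalhydrazide while the Boc carbamates are inert to hydrazine, so only the two terminal primary amines are exposed.

Step 6
Reactants: 9 N4,N9-di-Boc-spermine; 10 3-(3,4-dihydroxyphenyl)propanoic acid (two molecules incorporated)
Product: 12 N4,N9-di-Boc-kukoamine A, via N-hydroxysuccinimide ester 11 (not isolated)
Conditions: 10 (2.2 equiv), N-hydroxysuccinimide (2.2 equiv), DCC (2.2 equiv), THF, 0 °C → rt, filter; then 9, iPr2NEt, THF/DMF, rt, argon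
Reagents that add atoms: none
Why: Active-ester amidation (carbodiimide/N-hydroxysuccinimide) is selective for the aliphatic primary amines over the catechol hydroxyls, as in the usual preparation of hydroxycinnamoyl polyamine amides from unprotected phenolic acids, and the internal nitrogens are blocked as Boc carbamates.

Step 7
Reactants: 12 N4,N9-di-Boc-kukoamine A
Product: 14 kukoamine A, via kukoamine A bis-hydrochloride 13 (not isolated)
Conditions: HCl (4 M in 1,4-dioxane), 0 °C → rt, argon; evaporate; then aq NaHCO3 to pH 8, argon
Reagents that add atoms: none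
Why: Acidolytic Boc cleavage releases both secondary amines with only gaseous co-products, the amides and catechols being stable to anhydrous acid, and mild bicarbonate neutralisation under argon should give the free base.

**Compound list**

1 | 1,4-diaminobutane (putrescine) | NCCCCN | starting material
2 | N,N'-di-Boc-1,4-diaminobutane (di-tert-butyl butane-1,4-diyldicarbamate) | CC(C)(C)OC(=O)NCCCCNC(=O)OC(C)(C)C | intermediate
3 | ethyl bromoacetate | CCOC(=O)CBr | starting material
4 | diethyl N,N'-di-Boc-N,N'-butane-1,4-diylbisglycinate | CCOC(=O)CN(C(=O)OC(C)(C)C)CCCCN(C(=O)OC(C)(C)C)CC(=O)OCC | intermediate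
5 | N,N'-di-Boc-N,N'-butane-1,4-diylbisglycine | OC(=O)CN(C(=O)OC(C)(C)C)CCCCN(C(=O)OC(C)(C)C)CC(=O)O | intermediate
6 | N-(2-bromoethyl)phthalimide | O=C1c2ccccc2C(=O)N1CCBr | starting material
7 | mono-coupled acid, N-Boc-N-[4-[Boc(3-phthalimidopropyl)amino]butyl]glycine (formed in the flask, not isolated) | OC(=O)CN(C(=O)OC(C)(C)C)CCCCN(C(=O)OC(C)(C)C)CCCN1C(=O)c2ccccc2C1=O | intermediate
8 | N1,N12-diphthaloyl-N4,N9-di-Boc-spermine | O=C1c2ccccc2C(=O)N1CCCN(C(=O)OC(C)(C)C)CCCCN(C(=O)OC(C)(C)C)CCCN1C(=O)c2ccccc2C1=O | intermediate
9 | N4,N9-di-Boc-spermine | NCCCN(C(=O)OC(C)(C)C)CCCCN(C(=O)OC(C)(C)C)CCCN | intermediate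
10 | 3-(3,4-dihydroxyphenyl)propanoic acid | O=C(O)CCc1ccc(O)c(O)c1 | starting material
11 | N-succinimidyl 3-(3,4-dihydroxyphenyl)propanoate (formed in the flask, not isolated) | O=C(CCc1ccc(O)c(O)c1)ON1C(=O)CCC1=O | intermediate
12 | N4,N9-di-Boc-kukoamine A | O=C(CCc1ccc(O)c(O)c1)NCCCN(C(=O)OC(C)(C)C)CCCCN(C(=O)OC(C)(C)C)CCCNC(=O)CCc1ccc(O)c(O)c1 | intermediate
13 | kukoamine A bis-hydrochloride (formed in the flask, not isolated) | O=C(CCc1ccc(O)c(O)c1)NCCC[NH2+]CCCC[NH2+]CCCNC(=O)CCc1ccc(O)c(O)c1.[Cl-].[Cl-] | intermediate
14 | kukoamine A | O=C(CCc1ccc(O)c(O)c1)NCCCNCCCCNCCCNC(=O)CCc1ccc(O)c(O)c1 | target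

**Step count**

Total step count: 7. Longest linear sequence: 7 steps (1 → 14); compounds 3, 6 and 10 enter as purchased materials.

**Steps most likely to fail**

1. Step 4. Protodecarboxylation, O-alkylation of the carboxylate by the bromide and base-induced loss of HBr from the bromide may outpace the second C–C coupling, so that mono-coupled and N-methyl material accumulates; slow opening of the imide rings by wet carbonate is a further drain. The fallback abandons the radical disconnection, sets out from 1 and rejoins the route at 9. Diamine 1 would be doubly cyanoethylated with acrylonitrile (2 equiv, EtOH, 0 °C → rt) to N,N'-bis(2-cyanoethyl)-1,4-diaminobutane F1. Both secondary amines would then be protected with Boc2O to give N,N'-di-Boc-N,N'-bis(2-cyanoethyl)-1,4-diaminobutane F2. Finally the two nitriles would be hydrogenated (H2, Raney Ni, NH3/MeOH) to the primary amines of 9.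

2. Step 6. The catechol hydroxyls may be O-acylated, the activated acid may self-condense, and the catechol may oxidise in air under the basic coupling conditions. The fallback masks the catechol, sets out from 10 and rejoins the route at 12. Acid 10 would be perbenzylated (BnBr, K2CO3, DMF) to benzyl 3-[3,4-bis(benzyloxy)phenyl]propanoate F3 and the ester saponified (NaOH, THF/MeOH/H2O) to 3-[3,4-bis(benzyloxy)phenyl]propanoic acid F4. This would be converted with N-hydroxysuccinimide and DCC into the isolable N-succinimidyl 3-[3,4-bis(benzyloxy)phenyl]propanoate F5, which would acylate 9 to give N4,N9-di-Boc-tetra-O-benzylkukoamine A F6. Hydrogenolysis (H2, 10% Pd/C, MeOH/EtOAc) would then remove the four benzyl ethers to give 12.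

3. Step 7. The tert-butyl cation released on Boc cleavage may alkylate the electron-rich catechol rings (Friedel–Crafts tert-butylation), and the catechols may oxidise during neutralisation. The fallback moves Boc cleavage ahead of the introduction of the catechols, sets out from 9 and rejoins the route at 14. Compound 9 would be treated with HCl in 1,4-dioxane to give spermine F7, handled as its tetrahydrochloride and freed with iPr2NEt in the acylation flask. Its two primary amino groups would then be acylated selectively with two equivalents of the N-hydroxysuccinimide ester 11 (prepared as in step 6) at −20 → 0 °C in MeOH/CH2Cl2 under argon, relying on the known preference of active esters for primary over secondary amines in polyamines, to give 14 directly.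

**Further compounds**

F1 | step 4 | N,N'-bis(2-cyanoethyl)-1,4-diaminobutane | N#CCCNCCCCNCCC#N
F2 | step 4 | N,N'-di-Boc-N,N'-bis(2-cyanoethyl)-1,4-diaminobutane | N#CCCN(C(=O)OC(C)(C)C)CCCCN(C(=O)OC(C)(C)C)CCC#N
F3 | step 6 | benzyl 3-[3,4-bis(benzyloxy)phenyl]propanoate | O=C(CCc1ccc(OCc2ccccc2)c(OCc2ccccc2)c1)OCc1ccccc1
F4 | step 6 | 3-[3,4-bis(benzyloxy)phenyl]propanoic acid | O=C(O)CCc1ccc(OCc2ccccc2)c(OCc2ccccc2)c1
F5 | step 6 | N-succinimidyl 3-[3,4-bis(benzyloxy)phenyl]propanoate | O=C(CCc1ccc(OCc2ccccc2)c(OCc2ccccc2)c1)ON1C(=O)CCC1=O
F6 | step 6 | N4,N9-di-Boc-tetra-O-benzylkukoamine A | O=C(CCc1ccc(OCc2ccccc2)c(OCc2ccccc2)c1)NCCCN(C(=O)OC(C)(C)C)CCCCN(C(=O)OC(C)(C)C)CCCNC(=O)CCc1ccc(OCc2ccccc2)c(OCc2ccccc2)c1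
F7 | step 7 | spermine | NCCCNCCCCNCCCN
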